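**Plan**
- Target: an eriodictyol-type flavanone (rings A, B, C) is bonded through C3 to C8'' of a (2S)-naringenin unit (rings A'', B'', C''). The (2R,3R) descriptors place H-2 and H-3 cis, the less stable array, so C3 must be carried to the end without base.
- Cuts, last bond first: seven O–benzyl bonds; C4–C4a (Friedel–Crafts); O1–C2 (Mitsunobu ether); C2–C3 (aldol); C8''-allyl back from C8''-CH2CO2H; C8''–C8a'' and C4a''–C5'' (benzannulation); C2''–C3'' and O1''–C8a'' (hetero-Diels–Alder).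
- Enabling feature: ring A'' (C4a''–C5''–C6''–C7''–C8''–C8a'') is a 5'',7''-resorcinol fused along C4a''–C8a'' to pyranone ring C'', with the inter-unit carbon on C8'' ortho to O1''. C5''–C8'' maps onto a 4-substituted 1,3-bis(silyloxy)diene and C4a''=C8a'' onto the acceptor-activated enone C=C of a 2-aryl-dihydropyranone, so C8'' versus C6'' is decided by construction.
- Forward order: ring C'', then ring A'' (key step), then allyl to arylacetic acid, then the acyclic C2–C3 aldol, then the aryl ether, then ring C. Ring A and both B rings are bought.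
- Stereochemistry: C2'' comes from the BINOL–Ti(OiPr)4-catalysed hetero-Diels–Alder. C3 and C2 come from an oxazolidinone-controlled anti-aldol, and C2 is then inverted in the Mitsunobu step (anti becomes syn, which closes to cis).

Key step: step 7

Assumption: (S)-BINOL/Ti(OiPr)4 is taken to direct the diene to the Si face of 1, and the MgCl2-catalysed aldol of the arylacetyl imide is taken to follow the facial sense of the parent propionyl imide; ligand and auxiliary are both sold as either antipode.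

Step 1
Reactants: 1 4-(benzyloxy)benzaldehyde; 2 Danishefsky's diene
Product: 4 (2S)-2-[4-(benzyloxy)phenyl]-2,3-dihydro-4H-pyran-4-one, via silyl aldol adduct 3 (not isolated)
Conditions: (S)-BINOL (20 mol%), Ti(OiPr)4 (10 mol%), 4 Å MS, Et2O, −20 °C; then TFA (cat.), CH2Cl2, 0 °C
Reagents that add atoms: none
Why: Catalytic asymmetric hetero-Diels–Alder reaction by the Mukaiyama aldol/cyclisation pathway, in which the BINOL–titanium complex leaves the Si face of the bound aldehyde open to the diene terminus and so sets C2'' as S, after which acid closes the ring with loss of methoxysilane.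

Step 2
Reactants: 4 (2S)-2-[4-(benzyloxy)phenyl]-2,3-dihydro-4H-pyran-4-one
Product: 6 (2S)-2-[4-(benzyloxy)phenyl]-5-(phenylsulfanyl)-2,3-dihydro-4H-pyran-4-one, via chloro sulfide adduct 5 (not isolated)
Conditions: PhSH, NCS, CH2Cl2, 0 °C (PhSCl in situ); add 4, −78 → 0 °C; Et3N, 0 °C
Reagents that add atoms: thiophenol, Sc1ccccc1 (delivered as PhSCl)
Why: Electrophilic α-sulfenylation of a vinylogous ester by addition–elimination, the same pattern as its α-halogenation with NBS or NIS: the sulfenyl chloride attacks the nucleophilic C5, chloride caps C6 and Et3N removes HCl without touching C2.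

Step 3
Reactants: 6 (2S)-2-[4-(benzyloxy)phenyl]-5-(phenylsulfanyl)-2,3-dihydro-4H-pyran-4-one
Product: 7 (2S)-2-[4-(benzyloxy)phenyl]-5-(phenylsulfinyl)-2,3-dihydro-4H-pyran-4-one (both sulfur epimers)
Conditions: mCPBA (1.0 equiv), CH2Cl2, −78 → −30 °C
Reagents that add atoms: mCPBA, O=C(OO)c1cccc(Cl)c1
Why: Sulfide-to-sulfoxide oxidation with one equivalent of peracid at low temperature is faster than attack on the push–pull C=C, and the sulfur configuration is irrelevant because the group is expelled in step 7.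

Step 4
Reactants: 8 methyl acetoacetate; 9 allyl bromide
Product: 10 methyl 3-oxohept-6-enoate
Conditions: NaH, THF, 0 °C; n-BuLi, 0 °C; 9, 0 °C → rt; aq. HCl
Reagents that add atoms: none
Why: γ-Alkylation of the acetoacetate dianion, whose more basic terminal carbanion is alkylated by the allylic bromide while the stabilised enolate stays untouched.

Step 5
Reactants: 10 methyl 3-oxohept-6-enoate
Product: 11 methyl 3-(trimethylsilyloxy)hepta-2,6-dienoate
Conditions: Me3SiCl, Et3N, hexane, rt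
Reagents that add atoms: chlorotrimethylsilane, C[Si](C)(C)Cl
Why: O-silylation of the enolised β-keto ester, the standard first stage in the preparation of 1,3-bis(silyl enol ethers).

Step 6
Reactants: 11 methyl 3-(trimethylsilyloxy)hepta-2,6-dienoate
Product: 12 1-methoxy-1,3-bis(trimethylsilyloxy)hepta-1,3,6-triene (geometric isomers, mainly 3Z)
Conditions: LiN(iPr)2, THF, −78 °C; Me3SiCl, −78 → 0 °C
Reagents that add atoms: chlorotrimethylsilane, C[Si](C)(C)Cl
Why: Kinetic γ-deprotonation of the vinylogous ester and O-silylation of the dienolate, a preparation established for 4-alkyl and 4-allyl 1,3-bis(silyloxy)dienes, places the allyl group outward in the s-cis conformer.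

Step 7
Reactants: 7 (2S)-2-[4-(benzyloxy)phenyl]-5-(phenylsulfinyl)-2,3-dihydro-4H-pyran-4-one; 12 1-methoxy-1,3-bis(trimethylsilyloxy)hepta-1,3,6-triene
Product: 15 (2S)-8-allyl-2-[4-(benzyloxy)phenyl]-5,7-dihydroxychroman-4-one, via sulfinyl cycloadduct 13 (not isolated), via cyclohexadiene ketal 14 (not isolated)
Conditions: 12 (2.5 equiv), toluene, 25 → 80 °C, no Lewis acid; then 1 M HCl, THF, 0 °C → rt
Reagents that add atoms: none
Why: Proposed new method: the electron-rich diene 12 should add across C5=C6 of 7, whose LUMO is lowered by the geminal ketone and sulfinyl acceptors, in a strongly asynchronous suprafacial [4+2] in which the allyl-bearing terminus C4 of 12 bonds first to C6 of 7 (C8''–C8a'') and the ketene-acetal carbon C1 then closes onto C5 (C5''–C4a''), so that ring A'' arises by six-membered cycloaddition. Suprafacial addition leaves H-8a'' cis to the sulfinyl group and makes it the only β-hydrogen within reach, so thermal syn-elimination of PhSOH gives 14 without base, whereas a halogen at C5 would activate less and would need an anti elimination that the cis adduct cannot offer, under base that could instead expel the ring oxygen. Acid then collapses the silyl methyl ketal at C5'', the C8''–H dienone tautomerises, and both silyl groups are lost to give the resorcinol ring. The closest known reaction types are the tandem Diels–Alder/sulfoxide elimination of 2-sulfinyl enones and sulfinylquinones, the cycloadditions of 3-acceptor-substituted chromones with siloxydienes, and the aromatising additions of Brassard- and Chan-type dienes to haloquinones. Only regiocontrol is required, and it follows from matching the largest HOMO coefficient (C4 of 12) with the β-carbon C6 of 7, which puts allyl on C8'' next to O1''; Lewis acids are left out because they would switch the diene to its 1,3-dinucleophile [3+3] mode through C2 and the ketone. The three transient stereocentres of 13 are erased on aromatisation, and C2'' lies outside the reacting π system and is untouched.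

Step 8
Reactants: 15 (2S)-8-allyl-2-[4-(benzyloxy)phenyl]-5,7-dihydroxychroman-4-one
Product: 16 (2S)-8-allyl-5,7-bis(benzyloxy)-2-[4-(benzyloxy)phenyl]chroman-4-one
Conditions: BnOH (3 equiv), PPh3 (3 equiv), DIAD (3 equiv), THF, 0 °C → rt
Reagents that add atoms: benzyl alcohol, OCc1ccccc1
Why: Double Mitsunobu O-alkylation, known also for the chelated 5-OH of 5-hydroxyflavanones, benzylates both phenols under essentially neutral conditions and so avoids the carbonate-induced retro-oxa-Michael opening that would racemise C2''.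

Step 9
Reactants: 16 (2S)-8-allyl-5,7-bis(benzyloxy)-2-[4-(benzyloxy)phenyl]chroman-4-one
Product: 18 {(2S)-5,7-bis(benzyloxy)-2-[4-(benzyloxy)phenyl]-4-oxochroman-8-yl}acetaldehyde, via vicinal diol 17 (not isolated)
Conditions: OsO4 (2 mol%), NaIO4 (4 equiv), 2,6-lutidine, dioxane–H2O (3:1), rt
Reagents that add atoms: OsO4, O=[Os](=O)(=O)=O (catalytic oxygen carrier); NaIO4, [Na+].[O-]I(=O)(=O)=O (terminal oxygen source)
Why: Lemieux–Johnson cleavage of the only alkene, buffered with lutidine, spares the electron-rich arenes that ozone or RuO4 would attack.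

Step 10
Reactants: 18 {(2S)-5,7-bis(benzyloxy)-2-[4-(benzyloxy)phenyl]-4-oxochroman-8-yl}acetaldehyde
Product: 19 {(2S)-5,7-bis(benzyloxy)-2-[4-(benzyloxy)phenyl]-4-oxochroman-8-yl}acetic acid
Conditions: NaClO2, NaH2PO4, 2-methyl-2-butene (excess), t-BuOH–THF–H2O, 0 °C → rt
Reagents that add atoms: NaClO2, [Na+].[O-]Cl=O
Why: Pinnick oxidation at buffered pH converts the aldehyde selectively, with excess alkene trapping HOCl before it can chlorinate C6''.

Step 11
Reactants: 19 {(2S)-5,7-bis(benzyloxy)-2-[4-(benzyloxy)phenyl]-4-oxochroman-8-yl}acetic acid; 20 (S)-4-benzyl-1,3-oxazolidin-2-one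
Product: 22 (4S)-4-benzyl-3-({(2S)-5,7-bis(benzyloxy)-2-[4-(benzyloxy)phenyl]-4-oxochroman-8-yl}acetyl)-1,3-oxazolidin-2-one, via mixed pivalic anhydride 21 (not isolated)
Conditions: PivCl, Et3N, THF, −20 °C; then 20, LiCl, −20 °C → rt
Reagents that add atoms: none
Why: N-acylation of the oxazolidinone through the mixed pivalic anhydride with LiCl/Et3N needs no strong base, so the flavanone ketone is not enolised and C2'' is safe.

Step 12
Reactants: 22 (4S)-4-benzyl-3-({(2S)-5,7-bis(benzyloxy)-2-[4-(benzyloxy)phenyl]-4-oxochroman-8-yl}acetyl)-1,3-oxazolidin-2-one; 23 3,4-bis(benzyloxy)benzaldehyde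
Product: 25 (4S)-4-benzyl-3-[(2R,3S)-3-[3,4-bis(benzyloxy)phenyl]-2-{(2S)-5,7-bis(benzyloxy)-2-[4-(benzyloxy)phenyl]-4-oxochroman-8-yl}-3-hydroxypropanoyl]-1,3-oxazolidin-2-one, via silylated aldol adduct 24 (not isolated)
Conditions: MgCl2 (20 mol%), Et3N, Me3SiCl, EtOAc, rt; then citric acid (cat.), MeOH–THF, 0 °C
Reagents that add atoms: none
Why: Magnesium-halide-catalysed anti-selective Evans aldol, in which MgCl2/Et3N soft-enolise only the chelating α-aryl imide, the chelated Z-enolate meets the aromatic aldehyde on the face away from the benzyl group (C3 set as R), and silylation of the anti aldolate fixes the carbinol carbon as S.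

Step 13
Reactants: 25 the (2R,3S)-anti aldol imide; 26 3,5-bis(benzyloxy)phenol
Product: 27 (4S)-4-benzyl-3-[(2R,3R)-3-[3,4-bis(benzyloxy)phenyl]-3-[3,5-bis(benzyloxy)phenoxy]-2-{(2S)-5,7-bis(benzyloxy)-2-[4-(benzyloxy)phenyl]-4-oxochroman-8-yl}propanoyl]-1,3-oxazolidin-2-one
Conditions: 26 (1.5 equiv), PPh3, DIAD, toluene, −20 → 0 °C
Reagents that add atoms: none
Why: Mitsunobu etherification, in which the phenol displaces the oxyphosphonium group by SN2 with inversion so that the S carbinol becomes C2 (R) and anti becomes syn, while allylic strain in the imide keeps the α-C–H in the carbonyl plane and slows dehydration.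

Step 14
Reactants: 27 the (2R,3R)-syn aryl ether imide
Product: 29 (2R,3R)-3-[3,4-bis(benzyloxy)phenyl]-3-[3,5-bis(benzyloxy)phenoxy]-2-{(2S)-5,7-bis(benzyloxy)-2-[4-(benzyloxy)phenyl]-4-oxochroman-8-yl}propanoic acid, via peroxy acid 28 (not isolated)
Conditions: LiOH, H2O2, THF–H2O (3:1), 0 °C; aq. Na2SO3; 1 M HCl to pH 3, 0 °C
Reagents that add atoms: hydrogen peroxide, OO
Why: Hydroperoxide cleavage of the N-acyl oxazolidinone, in which the small and weakly basic HOO− attacks the exocyclic carbonyl at 0 °C under conditions known to preserve α-aryl stereocentres, and sulfite then reduces the peracid.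

Step 15
Reactants: 29 the (2R,3R)-β-aryloxy acid
Product: 31 (2R,3R)-5,7-bis(benzyloxy)-2-[3,4-bis(benzyloxy)phenyl]-3-{(2S)-5,7-bis(benzyloxy)-2-[4-(benzyloxy)phenyl]-4-oxochroman-8-yl}chroman-4-one, via mixed trifluoroacetic anhydride 30 (not isolated)
Conditions: (CF3CO)2O (2 equiv), CH2Cl2, −10 → 0 °C; cold aq. NaHCO3
Reagents that add atoms: none
Why: Intramolecular Friedel–Crafts acylation, in which the phloroglucinol-type ring is attacked at either of its two equivalent positions ortho to O1 in a six-membered closure at or below 0 °C and without base, so that C3 and the benzylic C2–O bond keep their configuration and the syn acid gives the cis-chromanone.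

Step 16
Reactants: 31 the hepta-O-benzyl biflavanone
Product: 32 (2R,3R)-2-(3,4-dihydroxyphenyl)-5,7-dihydroxy-3-[(2S)-5,7-dihydroxy-2-(4-hydroxyphenyl)-4-oxochroman-8-yl]chroman-4-one (CNP0105436.1)
Conditions: H2 (1 atm), 10% Pd/C, EtOAc–MeOH (1:1), rt
Reagents that add atoms: none
Why: Catalytic hydrogenolysis removes all seven benzyl ethers under neutral conditions that neither enolise C3 nor open either pyranone ring.

**Compound list**
1 | 4-(benzyloxy)benzaldehyde | O=Cc1ccc(OCc2ccccc2)cc1 | starting material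
2 | Danishefsky's diene, (E)-1-methoxy-3-(trimethylsilyloxy)buta-1,3-diene | CO/C=C/C(=C)O[Si](C)(C)C | starting material
3 | (1E,5S)-5-[4-(benzyloxy)phenyl]-1-methoxy-5-(trimethylsilyloxy)pent-1-en-3-one | CO/C=C/C(=O)C[C@@H](c1ccc(OCc2ccccc2)cc1)O[Si](C)(C)C | intermediate
4 | (2S)-2-[4-(benzyloxy)phenyl]-2,3-dihydro-4H-pyran-4-one | O=C1C[C@@H](c2ccc(OCc3ccccc3)cc2)OC=C1 | intermediate
5 | (2S)-2-[4-(benzyloxy)phenyl]-6-chloro-5-(phenylsulfanyl)oxan-4-one (C5/C6 epimers) | O=C1C[C@@H](c2ccc(OCc3ccccc3)cc2)OC(Cl)C1Sc1ccccc1 | intermediate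
6 | (2S)-2-[4-(benzyloxy)phenyl]-5-(phenylsulfanyl)-2,3-dihydro-4H-pyran-4-one | O=C1C[C@@H](c2ccc(OCc3ccccc3)cc2)OC=C1Sc1ccccc1 | intermediate
7 | (2S)-2-[4-(benzyloxy)phenyl]-5-(phenylsulfinyl)-2,3-dihydro-4H-pyran-4-one (both sulfur epimers) | O=C1C[C@@H](c2ccc(OCc3ccccc3)cc2)OC=C1S(=O)c1ccccc1 | intermediate
8 | methyl acetoacetate | CC(=O)CC(=O)OC | starting material
9 | allyl bromide | C=CCBr | starting material
10 | methyl 3-oxohept-6-enoate | COC(=O)CC(=O)CCC=C | intermediate
11 | methyl 3-(trimethylsilyloxy)hepta-2,6-dienoate | COC(=O)C=C(CCC=C)O[Si](C)(C)C | intermediate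
12 | 1-methoxy-1,3-bis(trimethylsilyloxy)hepta-1,3,6-triene | COC(O[Si](C)(C)C)=CC(O[Si](C)(C)C)=CCC=C | intermediate
13 | (2S)-8-allyl-2-[4-(benzyloxy)phenyl]-5-methoxy-4a-(phenylsulfinyl)-5,7-bis(trimethylsilyloxy)-2,3,4a,5,8,8a-hexahydrochromen-4-one | O=C1C[C@@H](c2ccc(OCc3ccccc3)cc2)OC2C(CC=C)C(O[Si](C)(C)C)=CC(OC)(O[Si](C)(C)C)C12S(=O)c1ccccc1 | intermediate
14 | (2S)-8-allyl-2-[4-(benzyloxy)phenyl]-5-methoxy-5,7-bis(trimethylsilyloxy)-2,3,5,8-tetrahydrochromen-4-one | O=C1C[C@@H](c2ccc(OCc3ccccc3)cc2)OC2=C1C(OC)(O[Si](C)(C)C)C=C(O[Si](C)(C)C)C2CC=C | intermediate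
15 | (2S)-8-allyl-2-[4-(benzyloxy)phenyl]-5,7-dihydroxychroman-4-one | O=C1C[C@@H](c2ccc(OCc3ccccc3)cc2)Oc2c1c(O)cc(O)c2CC=C | intermediate
16 | (2S)-8-allyl-5,7-bis(benzyloxy)-2-[4-(benzyloxy)phenyl]chroman-4-one | O=C1C[C@@H](c2ccc(OCc3ccccc3)cc2)Oc2c1c(OCc1ccccc1)cc(OCc1ccccc1)c2CC=C | intermediate
17 | (2S)-5,7-bis(benzyloxy)-2-[4-(benzyloxy)phenyl]-8-(2,3-dihydroxypropyl)chroman-4-one (carbinol epimers) | O=C1C[C@@H](c2ccc(OCc3ccccc3)cc2)Oc2c1c(OCc1ccccc1)cc(OCc1ccccc1)c2CC(O)CO | intermediate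
18 | {(2S)-5,7-bis(benzyloxy)-2-[4-(benzyloxy)phenyl]-4-oxochroman-8-yl}acetaldehyde | O=C1C[C@@H](c2ccc(OCc3ccccc3)cc2)Oc2c1c(OCc1ccccc1)cc(OCc1ccccc1)c2CC=O | intermediate
19 | {(2S)-5,7-bis(benzyloxy)-2-[4-(benzyloxy)phenyl]-4-oxochroman-8-yl}acetic acid | O=C1C[C@@H](c2ccc(OCc3ccccc3)cc2)Oc2c1c(OCc1ccccc1)cc(OCc1ccccc1)c2CC(=O)O | intermediate
20 | (S)-4-benzyl-1,3-oxazolidin-2-one | O=C1N[C@@H](Cc2ccccc2)CO1 | starting material
21 | mixed anhydride of 19 with pivalic acid | O=C1C[C@@H](c2ccc(OCc3ccccc3)cc2)Oc2c1c(OCc1ccccc1)cc(OCc1ccccc1)c2CC(=O)OC(=O)C(C)(C)C | intermediate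
22 | (4S)-4-benzyl-3-({(2S)-5,7-bis(benzyloxy)-2-[4-(benzyloxy)phenyl]-4-oxochroman-8-yl}acetyl)-1,3-oxazolidin-2-one | O=C1C[C@@H](c2ccc(OCc3ccccc3)cc2)Oc2c1c(OCc1ccccc1)cc(OCc1ccccc1)c2CC(=O)N1C(=O)OC[C@@H]1Cc1ccccc1 | intermediate
23 | 3,4-bis(benzyloxy)benzaldehyde | O=Cc1ccc(OCc2ccccc2)c(OCc2ccccc2)c1 | starting material
24 | O-trimethylsilyl ether of 25 | O=C1C[C@@H](c2ccc(OCc3ccccc3)cc2)Oc2c1c(OCc1ccccc1)cc(OCc1ccccc1)c2[C@H]([C@H](O[Si](C)(C)C)c1ccc(OCc2ccccc2)c(OCc2ccccc2)c1)C(=O)N1C(=O)OC[C@@H]1Cc1ccccc1 | intermediate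
25 | (2R,3S)-anti aldol imide (full name in step 12) | O=C1C[C@@H](c2ccc(OCc3ccccc3)cc2)Oc2c1c(OCc1ccccc1)cc(OCc1ccccc1)c2[C@H]([C@H](O)c1ccc(OCc2ccccc2)c(OCc2ccccc2)c1)C(=O)N1C(=O)OC[C@@H]1Cc1ccccc1 | intermediate
26 | 3,5-bis(benzyloxy)phenol | Oc1cc(OCc2ccccc2)cc(OCc2ccccc2)c1 | starting material
27 | (2R,3R)-syn aryl ether imide (full name in step 13) | O=C1C[C@@H](c2ccc(OCc3ccccc3)cc2)Oc2c1c(OCc1ccccc1)cc(OCc1ccccc1)c2[C@H]([C@@H](Oc1cc(OCc2ccccc2)cc(OCc2ccccc2)c1)c1ccc(OCc2ccccc2)c(OCc2ccccc2)c1)C(=O)N1C(=O)OC[C@@H]1Cc1ccccc1 | intermediate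
28 | peroxy acid corresponding to 29 | O=C1C[C@@H](c2ccc(OCc3ccccc3)cc2)Oc2c1c(OCc1ccccc1)cc(OCc1ccccc1)c2[C@H]([C@@H](Oc1cc(OCc2ccccc2)cc(OCc2ccccc2)c1)c1ccc(OCc2ccccc2)c(OCc2ccccc2)c1)C(=O)OO | intermediate
29 | (2R,3R)-β-aryloxy acid (full name in step 14) | O=C1C[C@@H](c2ccc(OCc3ccccc3)cc2)Oc2c1c(OCc1ccccc1)cc(OCc1ccccc1)c2[C@H]([C@@H](Oc1cc(OCc2ccccc2)cc(OCc2ccccc2)c1)c1ccc(OCc2ccccc2)c(OCc2ccccc2)c1)C(=O)O | intermediate
30 | mixed anhydride of 29 with trifluoroacetic acid | O=C1C[C@@H](c2ccc(OCc3ccccc3)cc2)Oc2c1c(OCc1ccccc1)cc(OCc1ccccc1)c2[C@H]([C@@H](Oc1cc(OCc2ccccc2)cc(OCc2ccccc2)c1)c1ccc(OCc2ccccc2)c(OCc2ccccc2)c1)C(=O)OC(=O)C(F)(F)F | intermediate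
31 | (2R,3R,2''S)-hepta-O-benzyl biflavanone (full name in step 15) | O=C1C[C@@H](c2ccc(OCc3ccccc3)cc2)Oc2c1c(OCc1ccccc1)cc(OCc1ccccc1)c2[C@H]1C(=O)c2c(OCc3ccccc3)cc(OCc3ccccc3)cc2O[C@H]1c1ccc(OCc2ccccc2)c(OCc2ccccc2)c1 | intermediate
32 | (2R,3R)-2-(3,4-dihydroxyphenyl)-5,7-dihydroxy-3-[(2S)-5,7-dihydroxy-2-(4-hydroxyphenyl)-4-oxochroman-8-yl]chroman-4-one | O=C1C[C@@H](c2ccc(O)cc2)Oc2c1c(O)cc(O)c2[C@H]1C(=O)c2c(O)cc(O)cc2O[C@H]1c1ccc(O)c(O)c1 | target

Total step count: 16. Longest linear sequence: 13 (steps 1–3 and 7–16, from 1).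

**Steps most likely to fail**

Step 7 (new method). The cycloaddition may be too slow relative to thermal decay or hydrolysis of 12. Silyl transfer may stop the reaction after the first C–C bond. The silyl ketene acetal may trigger a Pummerer-type reaction at sulfur. The acyl vinyl sulfoxide may react as an oxadiene with the ketene-acetal C=C.

The fallback uses known chemistry only, sets out from allyl bromide 9 and returns at 16. Ring A'' is bought and C8'' is fixed by a blocked Claisen rearrangement.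
- Commercial 1-[2-hydroxy-4,6-bis(benzyloxy)phenyl]ethanone is O-allylated with 9 (K2CO3, acetone, reflux) to 1-[2-(allyloxy)-4,6-bis(benzyloxy)phenyl]ethanone F1.
- Aromatic Claisen rearrangement (N,N-diethylaniline, 190 °C) can reach only the single free ortho carbon and gives 1-[3-allyl-4,6-bis(benzyloxy)-2-hydroxyphenyl]ethanone F2.
- Me2NCH(OMe)2 (toluene, 90 °C) gives (E)-1-[3-allyl-4,6-bis(benzyloxy)-2-hydroxyphenyl]-3-(dimethylamino)prop-2-en-1-one F3.
- Aqueous HCl in CH2Cl2 closes F3 to 8-allyl-5,7-bis(benzyloxy)chromen-4-one F4.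
- Rhodium-catalysed asymmetric 1,4-addition of 4-(benzyloxy)phenylboronic acid delivers 16. The catalyst is [RhOH(cod)]2 with an electron-poor MeO-BIPHEP-type bisphosphine of the antipode that gives 2S, in toluene–H2O.

Step 13. The activated alcohol may dehydrate to the α-aryl cinnamoyl imide. Ionisation at the electron-rich, crowded benzylic carbon may erode the inversion or lead to C-alkylation of the phenol.

The fallback sets out from acid 19 and returns at acid 29. The carbinol C–O bond is never broken.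
- Acid 19 is coupled as in step 11 with commercial (R)-4-benzyl-1,3-oxazolidin-2-one to the (4R)-auxiliary arylacetyl imide F5.
- An Evans boron syn-aldol (Bu2BOTf, iPr2NEt, CH2Cl2, −78 → 0 °C, then 23; buffered H2O2 work-up) gives the (2R,3R)-syn aldol imide F6, whose carbinol carbon already has the final configuration.
- The hydroxyl oxygen is arylated with retention by Chan–Lam coupling with commercial 3,5-bis(benzyloxy)phenylboronic acid (Cu(OAc)2, DMAP, 4 Å MS, O2, CH2Cl2, rt) to the (2R,3R)-syn aryl ether (4R)-imide F7.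
- LiOH/H2O2 cleavage as in step 14 gives 29.

Step 15. Acid may enolise the new ketone at C3, with drift towards the trans isomer. Acid may also ionise the C2–O bond, or the 7''-oxygen may capture the acyl group with loss of benzyl.

The fallback sets out from 29 and returns at 31. C3 is set after ring closure by kinetic protonation instead of being carried through.
- Acid 29 is cyclised without regard to C3 ((COCl)2, cat. DMF, CH2Cl2; then SnCl4, −78 °C) and taken on as the (2R,3S)-trans hepta-O-benzyl biflavanone F8.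
- Both ketones are converted with Me3SiOTf/Et3N (CH2Cl2, 0 °C) into the bis(trimethylsilyl enol ether) F9.
- F9 is protonated at −78 °C in toluene with the SnCl4·BINOL Lewis acid-assisted Brønsted acid, a known protonation of 2-aryl cyclic silyl enol ethers.
- The C2 aryl group sits pseudoaxial to avoid the C3 aryl group, so the proton should enter anti to it and give the cis ketone 31. Protonation at C3'' creates no stereocentre.

**Further compounds**
F1 | step 7 | 1-[2-(allyloxy)-4,6-bis(benzyloxy)phenyl]ethanone | CC(=O)c1c(OCC=C)cc(OCc2ccccc2)cc1OCc1ccccc1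
F2 | step 7 | 1-[3-allyl-4,6-bis(benzyloxy)-2-hydroxyphenyl]ethanone | CC(=O)c1c(O)c(CC=C)c(OCc2ccccc2)cc1OCc1ccccc1
F3 | step 7 | (E)-1-[3-allyl-4,6-bis(benzyloxy)-2-hydroxyphenyl]-3-(dimethylamino)prop-2-en-1-one | CN(C)/C=C/C(=O)c1c(O)c(CC=C)c(OCc2ccccc2)cc1OCc1ccccc1
F4 | step 7 | 8-allyl-5,7-bis(benzyloxy)chromen-4-one | O=c1ccoc2c1c(OCc1ccccc1)cc(OCc1ccccc1)c2CC=C
F5 | step 13 | (4R)-4-benzyl-3-({(2S)-5,7-bis(benzyloxy)-2-[4-(benzyloxy)phenyl]-4-oxochroman-8-yl}acetyl)-1,3-oxazolidin-2-one | O=C1C[C@@H](c2ccc(OCc3ccccc3)cc2)Oc2c1c(OCc1ccccc1)cc(OCc1ccccc1)c2CC(=O)N1C(=O)OC[C@H]1Cc1ccccc1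
F6 | step 13 | (2R,3R)-syn aldol imide with the (4R)-auxiliary | O=C1C[C@@H](c2ccc(OCc3ccccc3)cc2)Oc2c1c(OCc1ccccc1)cc(OCc1ccccc1)c2[C@H]([C@@H](O)c1ccc(OCc2ccccc2)c(OCc2ccccc2)c1)C(=O)N1C(=O)OC[C@H]1Cc1ccccc1
F7 | step 13 | (2R,3R)-syn 3,5-bis(benzyloxy)phenyl ether imide with the (4R)-auxiliary | O=C1C[C@@H](c2ccc(OCc3ccccc3)cc2)Oc2c1c(OCc1ccccc1)cc(OCc1ccccc1)c2[C@H]([C@@H](Oc1cc(OCc2ccccc2)cc(OCc2ccccc2)c1)c1ccc(OCc2ccccc2)c(OCc2ccccc2)c1)C(=O)N1C(=O)OC[C@H]1Cc1ccccc1
F8 | step 15 | (2R,3S,2''S)-trans hepta-O-benzyl biflavanone (C3 epimer of 31) | O=C1C[C@@H](c2ccc(OCc3ccccc3)cc2)Oc2c1c(OCc1ccccc1)cc(OCc1ccccc1)c2[C@@H]1C(=O)c2c(OCc3ccccc3)cc(OCc3ccccc3)cc2O[C@H]1c1ccc(OCc2ccccc2)c(OCc2ccccc2)c1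
F9 | step 15 | 4,4''-bis(trimethylsilyl enol ether) of F8 (C2 and C2'' unchanged in space) | C[Si](C)(C)OC1=C[C@@H](c2ccc(OCc3ccccc3)cc2)Oc2c1c(OCc1ccccc1)cc(OCc1ccccc1)c2C1=C(O[Si](C)(C)C)c2c(OCc3ccccc3)cc(OCc3ccccc3)cc2O[C@H]1c1ccc(OCc2ccccc2)c(OCc2ccccc2)c1
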